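**Strategy**

Ring C is disconnected at O1–C2 and C3–C4, the two bonds on either side of C2–C3. A B-ring cinnamaldehyde then brings C2 and C3 (with its aldehyde carbon as a temporary substituent on C3), and an A-ring salicylaldehyde brings O1, C8a, C4a and C4. One amine-catalysed oxa-Michael–aldol condensation forms both bonds, closes the pyran ring and sets C2. Its precursors are the MOM-protected 2-hydroxy-5-prenylbenzaldehyde 9, obtained as a single regioisomer by formylating a symmetric phenol, and the geranylated (E)-enal 14. Decarbonylation, Wacker oxidation at C4 and MOM removal then give the flavanone.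

Key step: step 9

Assumption: the (S)-configured diarylprolinol silyl ether is taken to shield the Re face at C-β of the (E)-iminium ion of 14 (the usual steric model for this catalyst class), which gives (2R)-16; if a first sample shows the opposite sense, the commercially available (R)-catalyst is used with no other change.

Remark on descriptors: the spatial arrangement at C2 is the same from 15 to 19. The descriptor is R only in 16, where C3 (sp2, bearing the formyl group) outranks the aryl carbon, and S in 15, 17, 18 and 19.

Abbreviations: prenyl = 3-methylbut-2-en-1-yl; geranyl = (2E)-3,7-dimethylocta-2,6-dien-1-yl; MOM = methoxymethyl; TIPS = triisopropylsilyl.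

**Route**

Step 1
Reactants: 1 phloroglucinol
Product: 2 3,5-bis(methoxymethoxy)phenol
Conditions: MOMCl (2.0 equiv), i-Pr2NEt, DMF, 0 °C → rt; chromatography (mono-ether resubmitted)
Reagents that add atoms: chloromethyl methyl ether (MOMCl), COCCl
Why: O-alkylation of the phenol by the α-chloro ether (MOM protection); the three hydroxyls are equivalent, so about two equivalents of reagent should make the bis-ether the main component of a statistical mixture that is separable by chromatography.

Step 2
Reactants: 2 3,5-bis(methoxymethoxy)phenol
Product: 3 [3,5-bis(methoxymethoxy)phenoxy]triisopropylsilane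
Conditions: TIPSCl, imidazole, DMF, rt
Reagents that add atoms: chlorotriisopropylsilane (TIPSCl), CC(C)[Si](Cl)(C(C)C)C(C)C
Why: Imidazole-promoted O-silylation of the remaining phenol (silyl ether protection); the bulky, non-coordinating TIPS group tags the oxygen that later becomes O1, tolerates butyllithium and does not direct metalation.

Step 3
Reactants: 3 [3,5-bis(methoxymethoxy)phenoxy]triisopropylsilane; 4 prenyl bromide
Product: 6 [3,5-bis(methoxymethoxy)-4-prenylphenoxy]triisopropylsilane, via aryllithium 5 (not isolated)
Conditions: n-BuLi (1.1 equiv), THF, 0 °C; then CuI (10 mol%), 4, −78 °C → rt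
Reagents that add atoms: none
Why: Directed ortho-metalation: the two MOM ethers jointly direct butyllithium to the carbon between them (the positions next to OTIPS have only one director), and aryllithium 5 is then alkylated at the primary carbon of 4 under copper catalysis (SN2 allylation), which places prenyl between the two protected oxygens.

Step 4
Reactants: 6 [3,5-bis(methoxymethoxy)-4-prenylphenoxy]triisopropylsilane
Product: 7 3,5-bis(methoxymethoxy)-4-prenylphenol
Conditions: TBAF, THF, 0 °C → rt; aqueous work-up
Reagents that add atoms: none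
Why: Fluoride-induced cleavage of the aryl silyl ether (desilylation) frees only the oxygen para to prenyl; MOM ethers and the alkene are inert to fluoride.

Step 5
Reactants: 7 3,5-bis(methoxymethoxy)-4-prenylphenol
Product: 9 2-hydroxy-4,6-bis(methoxymethoxy)-5-prenylbenzaldehyde, via hydroxymethylphenol 8 (not isolated)
Conditions: MgCl2 (2 equiv), Et3N (4 equiv), (CH2O)n (6 equiv), THF, reflux; cold dilute HCl work-up
Reagents that add atoms: formaldehyde (as paraformaldehyde), C=O
Why: Casnati–Skattebøl ortho-formylation: the magnesium phenoxide delivers formaldehyde to an ortho carbon and the resulting benzylic alkoxide 8 is oxidised by a second formaldehyde through hydride transfer; the two ortho positions of 7 are equivalent by symmetry and are the only free ring positions, so a single salicylaldehyde with prenyl para to the free OH is expected.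

Step 6
Reactants: 10 4-hydroxybenzaldehyde; 11 geranyl bromide
Product: 12 3-geranyl-4-hydroxybenzaldehyde
Conditions: 11 (1.0 equiv), 10% aq. KOH, rt; then dilute HCl; chromatography
Reagents that add atoms: none
Why: Ortho C-alkylation of an ambident phenoxide in water, where hydrogen bonding to oxygen favours attack through carbon and the para position is blocked; SN2 displacement at the primary carbon keeps the (E) geometry, and the O-geranyl ether formed alongside is removed by chromatography.

Step 7
Reactants: 12 3-geranyl-4-hydroxybenzaldehyde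
Product: 13 3-geranyl-4-(methoxymethoxy)benzaldehyde
Conditions: MOMCl, i-Pr2NEt, CH2Cl2, 0 °C → rt
Reagents that add atoms: chloromethyl methyl ether (MOMCl), COCCl
Why: MOM protection of the phenol (O-alkylation with an α-chloro ether under amine base) leaves the aldehyde and the diene untouched and matches the A-ring protection, so that one acid treatment unmasks all phenols at the end.

Step 8
Reactants: 13 3-geranyl-4-(methoxymethoxy)benzaldehyde
Product: 14 (E)-3-[3-geranyl-4-(methoxymethoxy)phenyl]prop-2-enal
Conditions: Ph3P=CHCHO (1.3 equiv), toluene, 80 °C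
Reagents that add atoms: (triphenylphosphoranylidene)acetaldehyde, O=CC=P(c1ccccc1)(c1ccccc1)c1ccccc1
Why: Wittig olefination with the formyl-stabilised ylide extends the aldehyde by two carbons and gives the (E)-enal, as is normal for stabilised ylides; a modest excess of ylide and moderate temperature limit a second homologation.

Step 9
Reactants: 9 2-hydroxy-4,6-bis(methoxymethoxy)-5-prenylbenzaldehyde; 14 (E)-3-[3-geranyl-4-(methoxymethoxy)phenyl]prop-2-enal (1.3 equiv)
Product: 16 (2R)-2-[3-geranyl-4-(methoxymethoxy)phenyl]-5,7-bis(methoxymethoxy)-6-prenyl-2H-chromene-3-carbaldehyde, via aldol adduct 15 (not isolated)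
Conditions: (S)-2-[diphenyl(triethylsilyloxy)methyl]pyrrolidine (20 mol%), 2-nitrobenzoic acid (20 mol%), 4 Å MS, toluene, rt
Reagents that add atoms: none
Why: The catalyst condenses with enal 14 to an (E)-iminium ion whose Re face at C-β is blocked by the diphenyl(silyloxy)methyl arm, so the phenolic oxygen of 9 adds to the Si face and forms O1–C2 in the R sense, which is the C2 geometry of the target. The enamine so formed attacks the ortho formyl group in a 6-exo-trig (enol-exo) aldol closure that forms C3–C4 and the pyran ring, and dehydration of aldol 15 with hydrolysis of the catalyst makes the sequence irreversible. The closest known reaction type is the secondary-amine-catalysed domino oxa-Michael–aldol condensation of salicylaldehydes with cinnamaldehydes to 2-aryl-2H-chromene-3-carbaldehydes. C2 is controlled by the catalyst alone, and the acid co-catalyst and molecular sieves speed iminium turnover and dehydration so that ring closure outruns retro-oxa-Michael equilibration. Regiochemistry needs no control, because 9 has a single free phenol ortho to the formyl group and its other two oxygens are MOM ethers, which fixes prenyl at C6. The formyl group left on C3 has served only as activating handle and is removed in step 10.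

Step 10
Reactants: 16 (2R)-2-[3-geranyl-4-(methoxymethoxy)phenyl]-5,7-bis(methoxymethoxy)-6-prenyl-2H-chromene-3-carbaldehyde
Product: 17 (2S)-2-[3-geranyl-4-(methoxymethoxy)phenyl]-5,7-bis(methoxymethoxy)-6-prenyl-2H-chromene
Conditions: RhCl(PPh3)3 (1.1 equiv), degassed toluene, 110 °C
Reagents that add atoms: none
Why: Tsuji–Wilkinson decarbonylation: Rh(I) inserts into the formyl C–H bond, CO migrates to the metal and reductive elimination leaves H on C3 with the C3=C4 bond in place, as established for α,β-unsaturated aldehydes; C2 is not involved, and the trisubstituted side-chain alkenes do not compete for rhodium.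

Step 11
Reactants: 17 (2S)-2-[3-geranyl-4-(methoxymethoxy)phenyl]-5,7-bis(methoxymethoxy)-6-prenyl-2H-chromene
Product: 18 (2S)-2-[3-geranyl-4-(methoxymethoxy)phenyl]-5,7-bis(methoxymethoxy)-6-prenyl-2,3-dihydro-4H-chromen-4-one
Conditions: PdCl2 (10 mol%), CuCl (20 mol%), O2 (1 atm), DMF/H2O (7:1), rt → 40 °C
Reagents that add atoms: water, O (source of the carbonyl oxygen; O2 is the terminal oxidant and ends as water)
Why: Tsuji–Wacker oxidation: Pd(II) activates the C3=C4 styrene-type alkene and water adds to C4, the carbon that best carries positive charge (benzylic, conjugated with the oxygens on C5, C7 and C8a, and remote from the electron-withdrawing allylic O1–C2 bond), after which β-hydride elimination and tautomerisation give the C4 ketone; the trisubstituted prenyl and geranyl alkenes are too hindered for oxypalladation, all phenols are still capped so no oxidative cyclisation can occur, and the near-neutral medium leaves the MOM ethers and C2 untouched.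

Step 12
Reactants: 18 (2S)-2-[3-geranyl-4-(methoxymethoxy)phenyl]-5,7-bis(methoxymethoxy)-6-prenyl-2,3-dihydro-4H-chromen-4-one
Product: 19 target
Conditions: 3 M aq. HCl/MeOH (1:4), 40 °C, short reaction time
Reagents that add atoms: none
Why: Acid-catalysed transacetalisation with methanol (MOM ether cleavage) frees the three phenols; the flavanone ring does not open under mild acid, so C2 stays S, and a short reaction time at moderate temperature limits acid-induced cyclisation of the prenyl and geranyl chains onto the neighbouring phenols.

**Compound list**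

1 | phloroglucinol (benzene-1,3,5-triol) | Oc1cc(O)cc(O)c1 | starting material
2 | 3,5-bis(methoxymethoxy)phenol | COCOc1cc(O)cc(OCOC)c1 | intermediate
3 | [3,5-bis(methoxymethoxy)phenoxy]triisopropylsilane | COCOc1cc(OCOC)cc(O[Si](C(C)C)(C(C)C)C(C)C)c1 | intermediate
4 | prenyl bromide (1-bromo-3-methylbut-2-ene) | CC(C)=CCBr | starting material
5 | [2,6-bis(methoxymethoxy)-4-(triisopropylsilyloxy)phenyl]lithium (not isolated) | [Li]c1c(OCOC)cc(O[Si](C(C)C)(C(C)C)C(C)C)cc1OCOC | intermediate
6 | [3,5-bis(methoxymethoxy)-4-prenylphenoxy]triisopropylsilane | CC(C)=CCc1c(OCOC)cc(O[Si](C(C)C)(C(C)C)C(C)C)cc1OCOC | intermediate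
7 | 3,5-bis(methoxymethoxy)-4-prenylphenol | CC(C)=CCc1c(OCOC)cc(O)cc1OCOC | intermediate
8 | 2-(hydroxymethyl)-3,5-bis(methoxymethoxy)-4-prenylphenol, present as its magnesium salt (not isolated) | OCc1c(O)cc(OCOC)c(CC=C(C)C)c1OCOC | intermediate
9 | 2-hydroxy-4,6-bis(methoxymethoxy)-5-prenylbenzaldehyde | O=Cc1c(O)cc(OCOC)c(CC=C(C)C)c1OCOC | intermediate
10 | 4-hydroxybenzaldehyde | O=Cc1ccc(O)cc1 | starting material
11 | geranyl bromide, (2E)-1-bromo-3,7-dimethylocta-2,6-diene | CC(C)=CCC/C(C)=C/CBr | starting material
12 | 3-geranyl-4-hydroxybenzaldehyde | CC(C)=CCC/C(C)=C/Cc1cc(C=O)ccc1O | intermediate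
13 | 3-geranyl-4-(methoxymethoxy)benzaldehyde | CC(C)=CCC/C(C)=C/Cc1cc(C=O)ccc1OCOC | intermediate
14 | (E)-3-[3-geranyl-4-(methoxymethoxy)phenyl]prop-2-enal | CC(C)=CCC/C(C)=C/Cc1cc(/C=C/C=O)ccc1OCOC | intermediate
15 | (2S)-2-[3-geranyl-4-(methoxymethoxy)phenyl]-4-hydroxy-5,7-bis(methoxymethoxy)-6-prenylchromane-3-carbaldehyde, C3 and C4 undefined, held as its iminium/enamine with the catalyst (not isolated) | CC(C)=CCC/C(C)=C/Cc1cc([C@@H]2C(C=O)C(O)c3c(cc(OCOC)c(CC=C(C)C)c3OCOC)O2)ccc1OCOC | intermediate
16 | (2R)-2-[3-geranyl-4-(methoxymethoxy)phenyl]-5,7-bis(methoxymethoxy)-6-prenyl-2H-chromene-3-carbaldehyde | CC(C)=CCC/C(C)=C/Cc1cc([C@@H]2C(C=O)=Cc3c(cc(OCOC)c(CC=C(C)C)c3OCOC)O2)ccc1OCOC | intermediate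
17 | (2S)-2-[3-geranyl-4-(methoxymethoxy)phenyl]-5,7-bis(methoxymethoxy)-6-prenyl-2H-chromene | CC(C)=CCC/C(C)=C/Cc1cc([C@@H]2C=Cc3c(cc(OCOC)c(CC=C(C)C)c3OCOC)O2)ccc1OCOC | intermediate
18 | (2S)-2-[3-geranyl-4-(methoxymethoxy)phenyl]-5,7-bis(methoxymethoxy)-6-prenyl-2,3-dihydro-4H-chromen-4-one | CC(C)=CCC/C(C)=C/Cc1cc([C@@H]2CC(=O)c3c(cc(OCOC)c(CC=C(C)C)c3OCOC)O2)ccc1OCOC | intermediate
19 | (2S)-2-(3-geranyl-4-hydroxyphenyl)-5,7-dihydroxy-6-prenyl-2,3-dihydro-4H-chromen-4-one | CC(C)=CCC/C(C)=C/Cc1cc([C@@H]2CC(=O)c3c(cc(O)c(CC=C(C)C)c3O)O2)ccc1O | target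

**Step count**

Total steps: 12.
Longest linear sequence: 9 steps (steps 1–5 and 9–12, from phloroglucinol); the B-ring branch (steps 6–8) joins at step 9.

**Steps most likely to fail**

1. Step 9 (key step). Aldol closure onto the electron-rich formyl group flanked by OH and OMOM may be slow. The reversible oxa-Michael step and γ-deprotonation of the product by the amine could then lower conversion or erode enantiopurity. Fallback: starting from 9 and 14, the annulation would be run without asymmetric induction, by carbonate-mediated phenoxide conjugate addition, enolate aldol closure and E1cB dehydration (K2CO3, 1,4-dioxane, reflux). This is a known entry to 2H-chromene-3-carbaldehydes from hindered salicylaldehydes and would give the racemic chromene aldehyde F1. Resolution by preparative HPLC on a polysaccharide chiral stationary phase would supply the (2R)-enantiomer, which is 16, and the route continues at step 10.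

2. Step 11. Hydroxypalladation may occur with the wrong orientation (oxygen at C3). The electron-rich flavene may also be oxidised to a flavylium species with loss of C2, or MOM groups may be partly lost to HCl formed in the medium. Fallback: starting from 17, rhodium-catalysed hydroboration with catecholborane ([Rh(cod)2]BF4, dppb, THF, 0 °C → rt) would be used. It places boron on the benzylic carbon of vinylarenes such as 2H-chromenes and ignores trisubstituted alkenes, and would give the benzylic boronate F2. Oxidation in the same flask (NaOH, H2O2) would give the flavan-4-ol F3 as a mixture of C4 epimers. Buffered Dess–Martin oxidation (NaHCO3, CH2Cl2) of F3 would give 18.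

3. Step 10. C2 configuration may be lost at about 110 °C through reversible electrocyclic opening of the 2H-chromene, or through rhodium hydride-mediated migration of C3=C4 into the achiral 4H-chromene. Decarbonylation of the hindered enal may also stall. Fallback: ring C would be closed by the chalcone route, without a formyl handle. Starting from 9, methylmagnesium bromide (THF, 0 °C) would give the carbinol F4, and MnO2 (CH2Cl2) the acetophenone F5. Claisen–Schmidt condensation with 13 (KOH, EtOH/H2O, rt) would give the 2'-hydroxychalcone F6. NaOAc in refluxing ethanol would give the racemic flavanone F7 by intramolecular oxa-Michael addition of the only free phenol. Preparative HPLC on a chiral stationary phase would give the (2S)-enantiomer, which is 18.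

**Further compounds**

F1 | step 9 | racemic 2-[3-geranyl-4-(methoxymethoxy)phenyl]-5,7-bis(methoxymethoxy)-6-prenyl-2H-chromene-3-carbaldehyde | CC(C)=CCC/C(C)=C/Cc1cc(C2C(C=O)=Cc3c(cc(OCOC)c(CC=C(C)C)c3OCOC)O2)ccc1OCOC
F2 | step 11 | 2-{(2S)-2-[3-geranyl-4-(methoxymethoxy)phenyl]-5,7-bis(methoxymethoxy)-6-prenylchroman-4-yl}-1,3,2-benzodioxaborole (C4 epimers) | CC(C)=CCC/C(C)=C/Cc1cc([C@@H]2CC(B3Oc4ccccc4O3)c3c(cc(OCOC)c(CC=C(C)C)c3OCOC)O2)ccc1OCOC
F3 | step 11 | (2S)-2-[3-geranyl-4-(methoxymethoxy)phenyl]-5,7-bis(methoxymethoxy)-6-prenylchroman-4-ol (C4 epimers) | CC(C)=CCC/C(C)=C/Cc1cc([C@@H]2CC(O)c3c(cc(OCOC)c(CC=C(C)C)c3OCOC)O2)ccc1OCOC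
F4 | step 10 | racemic 2-(1-hydroxyethyl)-3,5-bis(methoxymethoxy)-4-prenylphenol | CC(O)c1c(O)cc(OCOC)c(CC=C(C)C)c1OCOC
F5 | step 10 | 1-[2-hydroxy-4,6-bis(methoxymethoxy)-5-prenylphenyl]ethanone | CC(=O)c1c(O)cc(OCOC)c(CC=C(C)C)c1OCOC
F6 | step 10 | (E)-1-[2-hydroxy-4,6-bis(methoxymethoxy)-5-prenylphenyl]-3-[3-geranyl-4-(methoxymethoxy)phenyl]prop-2-en-1-one | CC(C)=CCC/C(C)=C/Cc1cc(/C=C/C(=O)c2c(O)cc(OCOC)c(CC=C(C)C)c2OCOC)ccc1OCOC
F7 | step 10 | racemic 2-[3-geranyl-4-(methoxymethoxy)phenyl]-5,7-bis(methoxymethoxy)-6-prenyl-2,3-dihydro-4H-chromen-4-one | CC(C)=CCC/C(C)=C/Cc1cc(C2CC(=O)c3c(cc(OCOC)c(CC=C(C)C)c3OCOC)O2)ccc1OCOC
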